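**Plan**

- Retrosynthesis: the three O–benzyl bonds and one ring C–Br bond are cut first, then two neighbouring bonds of the methoxy-bearing ring together (ring C–C(=O) and ring C–O), which gives an aryne and a chiral carboxylic acid.
- The acid is cut at Cα–CHAr2 (imide enolate plus benzhydryl cation) and at the acyl–auxiliary bond; the chromone is cut at O1–C2/C2–C3 and at the CH2–CH2 bond of a keto ester.
- Forward: enolate alkylation gives the keto ester, the pyranone ring of the chromone closes (the only ring made), then auxiliary attachment, benzhydrylation, auxiliary removal, aryne insertion and one hydrogenolysis.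
- Stereochemistry: the single R centre is set by (R)-4-benzyloxazolidin-2-one in a titanium-enolate alkylation and then travels as a carboxylate.
- Enabling feature: on the methoxy ring the ketone carbon and the free OH sit on adjacent ring carbons (acyl para, OH meta to OMe), the pattern an aryne leaves when it inserts into a carboxyl C–O bond. The epimerisable CH is bonded directly to that ketone carbon, so the ketone is made from a carboxylate without strong base or Lewis acid at that carbon.

Key step: step 11

Remark on the chemistry: the chelated Z enolate of the N-acyl oxazolidinone is assumed to react on the face away from the C4 benzyl group, as in other alkylations of this auxiliary. The descriptor is R in the imide, acid, ketones and target alike, because the ranking C=O > chromone C3 > benzhydryl CH > H holds in all of them.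

**Route**

Step 1
Reactants: 1 1-(4-benzyloxy-2-hydroxyphenyl)ethanone; 2 tert-butyl bromoacetate
Product: 3 tert-butyl 4-(4-benzyloxy-2-hydroxyphenyl)-4-oxobutanoate
Conditions: LiN(i-Pr)2 (2.2 equiv), THF, −78 → 0 °C; then 2, −78 °C → rt; aq NH4Cl
Reagents that add atoms: none
Why: two equivalents of amide base give the phenoxide–enolate dianion, whose carbon terminus is the more nucleophilic site and undergoes SN2 enolate alkylation with the α-bromo ester, the bulky tert-butyl ester resisting Claisen attack.

Step 2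
Reactants: 3 tert-butyl 4-(4-benzyloxy-2-hydroxyphenyl)-4-oxobutanoate
Product: 5 tert-butyl 2-(7-benzyloxy-4-oxo-4H-chromen-3-yl)acetate, via enaminone 4 (not isolated)
Conditions: Me2NCH(OMe)2 (2 equiv), toluene, 100 °C; then AcOH, 60 °C
Reagents that add atoms: N,N-dimethylformamide dimethyl acetal, COC(OC)N(C)C
Why: enaminone condensation at the ketone α-methylene followed by addition–elimination of the ortho phenol with loss of dimethylamine (chromone synthesis through an enaminone) closes the pyranone ring and leaves the acetate chain on C3.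

Step 3
Reactants: 5 tert-butyl 2-(7-benzyloxy-4-oxo-4H-chromen-3-yl)acetate
Product: 6 2-(7-benzyloxy-4-oxo-4H-chromen-3-yl)acetic acid
Conditions: CF3CO2H/CH2Cl2 (1:3), rt
Reagents that add atoms: none
Why: acidolysis of the tert-butyl ester with loss of isobutene frees the acid without the aqueous base that could open the chromone, and the aryl benzyl ether is stable to this acid at room temperature.

Step 4
Reactants: 6 2-(7-benzyloxy-4-oxo-4H-chromen-3-yl)acetic acid; 7 (R)-4-benzyloxazolidin-2-one
Product: 9 (R)-4-benzyl-3-[2-(7-benzyloxy-4-oxo-4H-chromen-3-yl)acetyl]oxazolidin-2-one, via mixed pivalic anhydride 8 (not isolated)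
Conditions: t-BuCOCl, Et3N, THF, −20 °C; then LiCl, 7, rt
Reagents that add atoms: pivaloyl chloride, CC(C)(C)C(=O)Cl (its acyl group is carried only by 8 and leaves as pivalate)
Why: N-acylation of the oxazolidinone through the mixed pivalic anhydride with LiCl and Et3N attaches the auxiliary at the unhindered carbonyl of the anhydride without any strong base.

Step 5
Reactants: 10 4,4'-dihydroxybenzophenone
Product: 11 4,4'-bis(benzyloxy)benzophenone
Conditions: BnBr (2.4 equiv), K2CO3, DMF, 60 °C
Reagents that add atoms: benzyl bromide, BrCc1ccccc1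
Why: Williamson ether synthesis on both phenoxides installs protecting groups that survive Lewis acid, hydroperoxide and fluoride and leave in the final hydrogenolysis.

Step 6
Reactants: 11 4,4'-bis(benzyloxy)benzophenone
Product: 13 bis(4-benzyloxyphenyl)methyl methyl ether, via bis(4-benzyloxyphenyl)methanol 12 (not isolated)
Conditions: NaBH4, THF/MeOH, 0 °C → rt; then HCl in MeOH (to pH 1), rt
Reagents that add atoms: methanol, CO
Why: borohydride reduction of the diaryl ketone gives the benzhydrol, which in acidic methanol ionises to the doubly para-alkoxy-stabilised benzhydryl cation and is captured by the solvent (SN1 etherification).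

Step 7
Reactants: 9 (R)-4-benzyl-3-[2-(7-benzyloxy-4-oxo-4H-chromen-3-yl)acetyl]oxazolidin-2-one; 13 bis(4-benzyloxyphenyl)methyl methyl ether
Product: 14 (R)-4-benzyl-3-[(R)-2-(7-benzyloxy-4-oxo-4H-chromen-3-yl)-3,3-bis(4-benzyloxyphenyl)propanoyl]oxazolidin-2-one
Conditions: TiCl4 (2.2 equiv), i-Pr2NEt (1.2 equiv), CH2Cl2, 0 °C; then 13, 0 °C
Reagents that add atoms: none
Why: in this auxiliary-controlled titanium-enolate SN1 alkylation (Evans alkylation) soft enolisation gives the chelated Z chlorotitanium enolate, the excess TiCl4 occupies the chromone carbonyl and ionises 13, and the benzhydryl cation attacks the enolate face opposite the C4 benzyl group of the (R)-auxiliary, which sets the α-carbon as R.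

Step 8
Reactants: 14 (R)-4-benzyl-3-[(R)-2-(7-benzyloxy-4-oxo-4H-chromen-3-yl)-3,3-bis(4-benzyloxyphenyl)propanoyl]oxazolidin-2-one
Product: 16 (R)-2-(7-benzyloxy-4-oxo-4H-chromen-3-yl)-3,3-bis(4-benzyloxyphenyl)propanoic acid, via peroxy acid 15 (not isolated)
Conditions: LiOH, H2O2, THF/H2O, 0 °C; then aq Na2SO3; 1 M HCl
Reagents that add atoms: hydrogen peroxide, OO
Why: hydroperoxide, weakly basic but strongly nucleophilic, attacks the exocyclic imide carbonyl (LiOOH cleavage of an N-acyl oxazolidinone), sulfite reduces the peracid, and at 0 °C neither the α-centre nor the vinylogous-ester C2=C3 bond of the chromone should be touched.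

Step 9
Reactants: 17 2,6-dibromo-4-methoxyphenol
Product: 18 (2,6-dibromo-4-methoxyphenoxy)trimethylsilane
Conditions: (Me3Si)2NH, THF, 70 °C; evaporate
Reagents that add atoms: hexamethyldisilazane, C[Si](C)(C)N[Si](C)(C)C
Why: O-silylation of the phenol by the disilazane is driven by loss of ammonia and gives the silyl ether free of salts.

Step 10
Reactants: 18 (2,6-dibromo-4-methoxyphenoxy)trimethylsilane
Product: 20 2-bromo-4-methoxy-6-(trimethylsilyl)phenyl trifluoromethanesulfonate, via lithium 2-bromo-4-methoxy-6-(trimethylsilyl)phenoxide 19 (not isolated)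
Conditions: n-BuLi (1.05 equiv), THF, −78 °C; then Tf2O, −78 °C → rt
Reagents that add atoms: trifluoromethanesulfonic anhydride, O=S(=O)(OS(=O)(=O)C(F)(F)F)C(F)(F)F
Why: bromine–lithium exchange at one of the two equivalent ortho bromines is followed by a 1,3 O→C silyl shift (retro-Brook rearrangement) to the lithium phenoxide, which is triflated in the same flask.

Step 11
Reactants: 16 (R)-2-(7-benzyloxy-4-oxo-4H-chromen-3-yl)-3,3-bis(4-benzyloxyphenyl)propanoic acid; 20 2-bromo-4-methoxy-6-(trimethylsilyl)phenyl trifluoromethanesulfonate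
Product: 23 (R)-1-(2-bromo-6-hydroxy-4-methoxyphenyl)-2-(7-benzyloxy-4-oxo-4H-chromen-3-yl)-3,3-bis(4-benzyloxyphenyl)propan-1-one, via 3-bromo-5-methoxybenzyne 21 (not isolated), via caesium aryl anion ester 22 (not isolated)
Conditions: 20 (1.5 equiv), CsF (4 equiv), THF, sealed tube, 125 °C
Reagents that add atoms: none
Why: Fluoride removes the silyl group of 20 and triflate leaves, releasing aryne 21; the caesium carboxylate formed from 16 and CsF adds through oxygen to the aryne carbon remote from bromine, and the aryl anion 22 attacks the carbonyl of its own aryl ester through a four-membered transition state that collapses by cleavage of the acyl C–O bond, leaving the ketone as its ortho phenoxide. The closest known reaction type is the fluoride-induced insertion of arynes into the C–O bond of carboxylic acids to give ortho-hydroxyaryl ketones (aryne O-arylation followed by an anionic Fries-type 1,3-acyl shift). No ring is closed, so no mode of closure arises, and no stereocentre is created: the existing R centre enters as a carboxylate, which is hard to enolise, and emerges beside a ketone whose ortho phenoxide lowers its α-acidity. The selectivity needed is the orientation of addition to the unsymmetrical aryne, and it is secured by the bromine on the carbon next to one aryne terminus, which distorts the aryne so that the remote terminus is the electrophilic one and stabilises the developing carbanion inductively, overriding the weak opposite preference of the methoxy group. The acyl shift must also outrun protonation of 22 and loss of bromide from it, which the intramolecular trap and the aprotic medium favour.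

Step 12
Reactants: 23 (R)-1-(2-bromo-6-hydroxy-4-methoxyphenyl)-2-(7-benzyloxy-4-oxo-4H-chromen-3-yl)-3,3-bis(4-benzyloxyphenyl)propan-1-one
Product: 24 (R)-2-(7-hydroxy-4-oxo-4H-chromen-3-yl)-1-(2-hydroxy-4-methoxyphenyl)-3,3-bis(4-hydroxyphenyl)propan-1-one
Conditions: H2 (1 atm), 10% Pd/C, NaOAc, THF/MeOH, rt
Reagents that add atoms: none
Why: heterogeneous hydrogenolysis cleaves the three aryl benzyl ethers and the aryl C–Br bond while NaOAc takes up the HBr, so no strong acid or base meets the α-centre, and the trisubstituted vinylogous-ester C2=C3 bond and the hydrogen-bonded aryl ketone should survive one atmosphere of hydrogen at room temperature.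

**Compound list**

1 | 1-(4-benzyloxy-2-hydroxyphenyl)ethanone | CC(=O)c1ccc(OCc2ccccc2)cc1O | starting material
2 | tert-butyl bromoacetate | CC(C)(C)OC(=O)CBr | starting material
3 | tert-butyl 4-(4-benzyloxy-2-hydroxyphenyl)-4-oxobutanoate | CC(C)(C)OC(=O)CCC(=O)c1ccc(OCc2ccccc2)cc1O | intermediate
4 | tert-butyl (E)-3-(4-benzyloxy-2-hydroxybenzoyl)-4-(dimethylamino)but-3-enoate (enaminone, not isolated) | CN(C)/C=C(\CC(=O)OC(C)(C)C)C(=O)c1ccc(OCc2ccccc2)cc1O | intermediate
5 | tert-butyl 2-(7-benzyloxy-4-oxo-4H-chromen-3-yl)acetate | CC(C)(C)OC(=O)Cc1coc2cc(OCc3ccccc3)ccc2c1=O | intermediate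
6 | 2-(7-benzyloxy-4-oxo-4H-chromen-3-yl)acetic acid | OC(=O)Cc1coc2cc(OCc3ccccc3)ccc2c1=O | intermediate
7 | (R)-4-benzyloxazolidin-2-one | O=C1N[C@H](Cc2ccccc2)CO1 | starting material
8 | 2-(7-benzyloxy-4-oxo-4H-chromen-3-yl)acetic pivalic anhydride (not isolated) | CC(C)(C)C(=O)OC(=O)Cc1coc2cc(OCc3ccccc3)ccc2c1=O | intermediate
9 | (R)-4-benzyl-3-[2-(7-benzyloxy-4-oxo-4H-chromen-3-yl)acetyl]oxazolidin-2-one | O=C1OC[C@@H](Cc2ccccc2)N1C(=O)Cc1coc2cc(OCc3ccccc3)ccc2c1=O | intermediate
10 | 4,4'-dihydroxybenzophenone | O=C(c1ccc(O)cc1)c1ccc(O)cc1 | starting material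
11 | 4,4'-bis(benzyloxy)benzophenone | O=C(c1ccc(OCc2ccccc2)cc1)c1ccc(OCc2ccccc2)cc1 | intermediate
12 | bis(4-benzyloxyphenyl)methanol (not isolated) | OC(c1ccc(OCc2ccccc2)cc1)c1ccc(OCc2ccccc2)cc1 | intermediate
13 | bis(4-benzyloxyphenyl)methyl methyl ether | COC(c1ccc(OCc2ccccc2)cc1)c1ccc(OCc2ccccc2)cc1 | intermediate
14 | (R)-4-benzyl-3-[(R)-2-(7-benzyloxy-4-oxo-4H-chromen-3-yl)-3,3-bis(4-benzyloxyphenyl)propanoyl]oxazolidin-2-one | O=C1OC[C@@H](Cc2ccccc2)N1C(=O)[C@@H](c1coc2cc(OCc3ccccc3)ccc2c1=O)C(c1ccc(OCc2ccccc2)cc1)c1ccc(OCc2ccccc2)cc1 | intermediate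
15 | (R)-2-(7-benzyloxy-4-oxo-4H-chromen-3-yl)-3,3-bis(4-benzyloxyphenyl)propaneperoxoic acid (not isolated) | OOC(=O)[C@@H](c1coc2cc(OCc3ccccc3)ccc2c1=O)C(c1ccc(OCc2ccccc2)cc1)c1ccc(OCc2ccccc2)cc1 | intermediate
16 | (R)-2-(7-benzyloxy-4-oxo-4H-chromen-3-yl)-3,3-bis(4-benzyloxyphenyl)propanoic acid | OC(=O)[C@@H](c1coc2cc(OCc3ccccc3)ccc2c1=O)C(c1ccc(OCc2ccccc2)cc1)c1ccc(OCc2ccccc2)cc1 | intermediate
17 | 2,6-dibromo-4-methoxyphenol | COc1cc(Br)c(O)c(Br)c1 | starting material
18 | (2,6-dibromo-4-methoxyphenoxy)trimethylsilane | COc1cc(Br)c(O[Si](C)(C)C)c(Br)c1 | intermediate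
19 | lithium 2-bromo-4-methoxy-6-(trimethylsilyl)phenoxide (not isolated) | COc1cc(Br)c([O-])c([Si](C)(C)C)c1.[Li+] | intermediate
20 | 2-bromo-4-methoxy-6-(trimethylsilyl)phenyl trifluoromethanesulfonate | COc1cc(Br)c(OS(=O)(=O)C(F)(F)F)c([Si](C)(C)C)c1 | intermediate
21 | 3-bromo-5-methoxybenzyne (not isolated) | COC1=CC#CC(Br)=C1 | intermediate
22 | 3-bromo-2-caesio-5-methoxyphenyl (R)-2-(7-benzyloxy-4-oxo-4H-chromen-3-yl)-3,3-bis(4-benzyloxyphenyl)propanoate (not isolated) | COc1cc(Br)[c-]c(OC(=O)[C@@H](c2coc3cc(OCc4ccccc4)ccc3c2=O)C(c2ccc(OCc3ccccc3)cc2)c2ccc(OCc3ccccc3)cc2)c1.[Cs+] | intermediate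
23 | (R)-1-(2-bromo-6-hydroxy-4-methoxyphenyl)-2-(7-benzyloxy-4-oxo-4H-chromen-3-yl)-3,3-bis(4-benzyloxyphenyl)propan-1-one | COc1cc(Br)c(C(=O)[C@@H](c2coc3cc(OCc4ccccc4)ccc3c2=O)C(c2ccc(OCc3ccccc3)cc2)c2ccc(OCc3ccccc3)cc2)c(O)c1 | intermediate
24 | (R)-2-(7-hydroxy-4-oxo-4H-chromen-3-yl)-1-(2-hydroxy-4-methoxyphenyl)-3,3-bis(4-hydroxyphenyl)propan-1-one | COc1ccc(C(=O)[C@@H](c2coc3cc(O)ccc3c2=O)C(c2ccc(O)cc2)c2ccc(O)cc2)c(O)c1 | target

**Step count and risks**

Total step count: 12. Longest linear sequence: 8 steps (1, 2, 3, 4, 7, 8, 11, 12).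

Step 11 is the most likely to fail. The aryl anion formed after carboxylate addition may be protonated before it reaches the carbonyl, stopping at the aryl ester, or may expel the neighbouring bromide to give a second aryne. The carboxylate may add in the opposite orientation, and hours at 125 °C with fluoride may erode the α-centre or open the chromone. The fallback makes the ketone without an aryne and without base. Acid 16 is condensed with thiophenol (EDC·HCl, HOBt, CH2Cl2, 0 °C) to S-phenyl (R)-2-(7-benzyloxy-4-oxo-4H-chromen-3-yl)-3,3-bis(4-benzyloxyphenyl)propanethioate F1. Separately, 2-bromo-5-methoxyphenol is benzylated (BnBr, K2CO3, DMF) to 2-benzyloxy-1-bromo-4-methoxybenzene F2, which bromine–lithium exchange and borylation (n-BuLi, B(Oi-Pr)3, THF, −78 °C, then aqueous acid) convert into (2-benzyloxy-4-methoxyphenyl)boronic acid F3. A Liebeskind–Srogl coupling of F1 with F3 (Pd2(dba)3, tri(2-furyl)phosphine, Cu(O2C-2-thienyl), THF, 50 °C) should give (R)-1-(2-benzyloxy-4-methoxyphenyl)-2-(7-benzyloxy-4-oxo-4H-chromen-3-yl)-3,3-bis(4-benzyloxyphenyl)propan-1-one F4. Hydrogenolysis of F4 under the conditions of step 12 comes back to the route at the target 24.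

Step 7 is second. TiCl4 may be sequestered by the chromone carbonyl so that enolisation or ionisation of 13 stalls, and the enolate may add to C2 of a Lewis-acid-activated chromone of a second molecule. The benzhydryl cation may also self-condense in a Friedel–Crafts sense, and facial selectivity may be poor. The fallback sets out from acid 6 and uses a thioimide auxiliary with catalytic nickel in place of stoichiometric titanium. Acid 6 is coupled with (R)-4-isopropyl-1,3-thiazolidine-2-thione (EDC·HCl, cat. DMAP, CH2Cl2) to 2-(7-benzyloxy-4-oxo-4H-chromen-3-yl)-1-[(R)-4-isopropyl-2-thioxothiazolidin-3-yl]ethanone F5. Direct SN1 alkylation of F5 with 13 ((Me3P)2NiCl2 cat., Et3SiOTf, 2,6-lutidine, CH2Cl2, −20 °C) proceeds through the chelated nickel enolate, again on the face away from the C4 substituent, and should give (R)-2-(7-benzyloxy-4-oxo-4H-chromen-3-yl)-3,3-bis(4-benzyloxyphenyl)-1-[(R)-4-isopropyl-2-thioxothiazolidin-3-yl]propan-1-one F6. The much more electrophilic thioimide is then hydrolysed briefly (LiOH, THF/H2O, 0 °C), which comes back to the route at acid 16.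

Step 8 is third. Exocyclic cleavage of the congested imide may be slow, so that endocyclic opening of the oxazolidinone competes. Hydroperoxide or hydroxide may epoxidise or open the chromone, and the α-centre may epimerise under base. The fallback sets out from imide 14 and avoids oxidant and oxygen bases. The weakly basic thiolate LiSEt (EtSH, n-BuLi, THF, 0 °C) displaces the auxiliary to give S-ethyl (R)-2-(7-benzyloxy-4-oxo-4H-chromen-3-yl)-3,3-bis(4-benzyloxyphenyl)propanethioate F7. Silver-assisted hydrolysis of F7 (AgNO3, THF/H2O, rt) then comes back to the route at acid 16.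

**Further compounds**

F1 | step 11 | S-phenyl (R)-2-(7-benzyloxy-4-oxo-4H-chromen-3-yl)-3,3-bis(4-benzyloxyphenyl)propanethioate | O=C(Sc1ccccc1)[C@@H](c1coc2cc(OCc3ccccc3)ccc2c1=O)C(c1ccc(OCc2ccccc2)cc1)c1ccc(OCc2ccccc2)cc1
F2 | step 11 | 2-benzyloxy-1-bromo-4-methoxybenzene | COc1ccc(Br)c(OCc2ccccc2)c1
F3 | step 11 | (2-benzyloxy-4-methoxyphenyl)boronic acid | COc1ccc(B(O)O)c(OCc2ccccc2)c1
F4 | step 11 | (R)-1-(2-benzyloxy-4-methoxyphenyl)-2-(7-benzyloxy-4-oxo-4H-chromen-3-yl)-3,3-bis(4-benzyloxyphenyl)propan-1-one | COc1ccc(C(=O)[C@@H](c2coc3cc(OCc4ccccc4)ccc3c2=O)C(c2ccc(OCc3ccccc3)cc2)c2ccc(OCc3ccccc3)cc2)c(OCc2ccccc2)c1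
F5 | step 7 | 2-(7-benzyloxy-4-oxo-4H-chromen-3-yl)-1-[(R)-4-isopropyl-2-thioxothiazolidin-3-yl]ethanone | CC(C)[C@@H]1CSC(=S)N1C(=O)Cc1coc2cc(OCc3ccccc3)ccc2c1=O
F6 | step 7 | (R)-2-(7-benzyloxy-4-oxo-4H-chromen-3-yl)-3,3-bis(4-benzyloxyphenyl)-1-[(R)-4-isopropyl-2-thioxothiazolidin-3-yl]propan-1-one | CC(C)[C@@H]1CSC(=S)N1C(=O)[C@@H](c1coc2cc(OCc3ccccc3)ccc2c1=O)C(c1ccc(OCc2ccccc2)cc1)c1ccc(OCc2ccccc2)cc1
F7 | step 8 | S-ethyl (R)-2-(7-benzyloxy-4-oxo-4H-chromen-3-yl)-3,3-bis(4-benzyloxyphenyl)propanethioate | CCSC(=O)[C@@H](c1coc2cc(OCc3ccccc3)ccc2c1=O)C(c1ccc(OCc2ccccc2)cc1)c1ccc(OCc2ccccc2)cc1
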